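**Retrosynthetic overview**
- The strategy rests on the 2,4-dibromo-6-alkylphenol ring, whose carbons read C(CH2–C9), C(OH), C(Br), CH, C(Br), CH. The first two are the carbons of an O-silyl ynol ether and the last four are C3–C6 of 3,5-dibromo-2-pyrone, so the arene is cut by a pyrone Diels–Alder/CO2-loss disconnection.
- Before that cut, the silyl group is removed and the CHBr–CMe2Cl terminus is traced back through a bromohydrin and an epoxide to a trisubstituted alkene.
- The ynol ether comes from a terminal alkyne, and this from the C12 aldehyde left when the lactone side chain of andrographolide is cleaved at C12=C13; the pyrone comes from coumalic acid.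
- Rings A and B with C5, C9, C10 and the C8 methylidene are taken intact from andrographolide. C4 is rebuilt by decarboxylative allylation of a C19 allyl β-keto ester (allyl then extended to homoprenyl), and C3–Br by reduction to the axial alcohol and Appel inversion.
- Ring order: decalin from the chiral pool; the arene is the only ring formed, in step 17.

Key step: step 17

Remark: labdane numbering is used for the decalin (C3 Br, C4 methyl and side chain, C8 methylidene, C9 benzylic CH2, C10 angular methyl); cycloadduct 22 is assumed to form as both bridgehead epimers, which is without consequence because both centres become arene carbons.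

**Route**

Step 1
Reactants: 1 andrographolide
Product: 2 andrographolide 3,19-acetonide (1,3-dioxane across O3 and C19; C14 hydroxyl free)
Conditions: Me2C(OMe)2, PPTS (cat.), toluene/DMSO, 80 °C
Reagents that add atoms: 2,2-dimethoxypropane, COC(C)(C)OC
Why: Acid-catalysed acetonide formation (transketalisation) joins the equatorial C3 hydroxyl and the axial C19 hydroxymethyl, which are gauche on neighbouring carbons, and leaves only the C14 alcohol free.

Step 2
Reactants: 2 andrographolide 3,19-acetonide
Product: 3 acetonide C12 aldehyde (C9–CH2–CHO; 3,19-O-isopropylidene-13,14,15,16-tetranor-ent-labd-8(17)-en-12-al)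
Conditions: KMnO4, THF/H2O, −10 °C
Reagents that add atoms: potassium permanganate KMnO4, [K+].[O-][Mn](=O)(=O)=O
Why: Permanganate oxidative cleavage of an alkene: the exposed, conjugated C12=C13 bond of the alkylidene lactone should take up MnO4− faster than the hindered, unconjugated C8 methylidene, and the cyclic manganate ester fragments to the C12 aldehyde and an α-keto lactone at low temperature.

Step 3
Reactants: 3 acetonide C12 aldehyde
Product: 4 3,19-diol with C12 masked as a 1,3-dioxolane
Conditions: HOCH2CH2OH (10 equiv), p-TsOH·H2O (cat.), CH2Cl2, 25 °C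
Reagents that add atoms: ethylene glycol, OCCO
Why: Acid-catalysed acetalisation of the aldehyde gives the base-, hydride- and oxidant-stable dioxolane, and the water it releases hydrolyses the acetonide in the same flask, so both hydroxyls are freed.

Step 4
Reactants: 4 diol dioxolane
Product: 5 3-oxo-19-al (β-keto aldehyde with quaternary C4), C12 dioxolane
Conditions: Dess–Martin periodinane (3 equiv), CH2Cl2, 0 → 25 °C
Reagents that add atoms: none
Why: Dess–Martin oxidation takes the secondary C3 alcohol to the ketone and the neopentyl C19 alcohol to the aldehyde under non-basic conditions in which the quaternary β-keto aldehyde does not deformylate.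

Step 5
Reactants: 5 β-keto aldehyde
Product: 6 3-oxo-19-oic acid (β-keto acid), C12 dioxolane, used at once
Conditions: NaClO2, NaH2PO4, 2-methylbut-2-ene, t-BuOH/H2O, 0 °C
Reagents that add atoms: sodium chlorite NaClO2, [Na+].[O-]Cl=O
Why: Pinnick oxidation converts the aldehyde into the acid while 2-methylbut-2-ene traps hypochlorous acid before it can reach the methylidene.

Step 6
Reactants: 6 β-keto acid
Product: 7 allyl 3-oxo-19-oate (allyl β-keto ester), C12 dioxolane
Conditions: allyl bromide, K2CO3, DMF, 0 → 20 °C
Reagents that add atoms: allyl bromide, C=CCBr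
Why: Carboxylate O-alkylation (SN2) under mild base esterifies the acid below its decarboxylation temperature, and C-alkylation cannot compete because C4 is quaternary.

Step 7
Reactants: 7 allyl β-keto ester
Product: 8 19-nor-3-ketone with quaternary C4 (allyl equatorial and anti to the C10 methyl, methyl axial), C12 dioxolane
Conditions: Pd(PPh3)4 (5 mol %), THF, 25 °C
Reagents that add atoms: none
Why: Tsuji decarboxylative allylation: oxidative addition of zerovalent palladium to the allyl ester and loss of CO2 generate the C3–C4 enolate regiospecifically, and the allyl group is delivered to the face of C4 opposite the axial C10 methyl, which sets the target's C4 configuration (methyl axial, carbon chain equatorial).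

Step 8
Reactants: 8 C4-allyl ketone
Product: 9 axial C3 alcohol (hydroxyl anti to the C10 methyl)
Conditions: LiBH(s-Bu)3, THF, −78 °C; then H2O
Reagents that add atoms: none
Why: Ketone reduction with a bulky trialkylborohydride (L-Selectride type) proceeds by equatorial attack at a carbonyl flanked by a quaternary carbon and so sets the axial alcohol needed for displacement with inversion.

Step 9
Reactants: 9 axial C3 alcohol
Product: 10 equatorial C3 bromide (C4 allyl), C12 dioxolane
Conditions: CBr4, PPh3, 2,6-lutidine, toluene, 25 → 60 °C
Reagents that add atoms: tetrabromomethane, BrC(Br)(Br)Br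
Why: Appel bromination: bromide displaces the alkoxyphosphonium group of the axial alcohol in an SN2 step with inversion, which places bromine equatorial as in the target, the non-ionising buffered medium being chosen to hold back elimination and methyl migration.

Step 10
Reactants: 10 C3 bromide with C4 allyl
Product: 12 primary alcohol (C4 3-hydroxypropyl), via alkyldisiamylborane 11 (not isolated)
Conditions: Sia2BH (from BH3·SMe2 and 2-methylbut-2-ene), THF, 0 °C; then NaOH, H2O2, 0 → 25 °C
Reagents that add atoms: hydrogen peroxide, OO
Why: Anti-Markovnikov hydroboration–oxidation with disiamylborane, which reacts far faster with the monosubstituted allyl terminus than with the hindered 1,1-disubstituted C8 methylidene, gives the primary alcohol.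

Step 11
Reactants: 12 primary alcohol
Product: 13 aldehyde (C4 3-oxopropyl)
Conditions: Dess–Martin periodinane, CH2Cl2, 0 → 25 °C
Reagents that add atoms: none
Why: Dess–Martin oxidation stops at the aldehyde and leaves the secondary bromide, the acetal and the methylidene untouched.

Step 12
Reactants: 13 aldehyde
Product: 14 C4 4-methylpent-3-enyl (homoprenyl) compound, C12 dioxolane
Conditions: i-PrPPh3I, n-BuLi, THF, 0 °C; then 13, −78 → 25 °C
Reagents that add atoms: isopropyltriphenylphosphonium iodide, CC(C)[P+](c1ccccc1)(c1ccccc1)c1ccccc1.[I-]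
Why: Wittig olefination with the non-stabilised isopropylidene ylide forms the trisubstituted alkene without a geometry issue, and the equatorial bromide, which has no antiperiplanar hydrogen, should resist elimination.

Step 13
Reactants: 14 homoprenyl dioxolane
Product: 15 C12 aldehyde (C9–CH2–CHO) with C3 bromide and C4 homoprenyl
Conditions: p-TsOH·H2O (cat.), THF/H2O (4:1), 40 °C
Reagents that add atoms: water, O
Why: Acid-catalysed acetal hydrolysis under mild aqueous conditions releases the aldehyde without hydrating or isomerising the two alkenes.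

Step 14
Reactants: 15 C12 aldehyde
Product: 16 terminal alkyne (C9–CH2–C≡CH)
Conditions: dimethyl (1-diazo-2-oxopropyl)phosphonate, K2CO3, MeOH, 0 → 25 °C
Reagents that add atoms: dimethyl (1-diazo-2-oxopropyl)phosphonate, COP(=O)(OC)C(=[N+]=[N-])C(C)=O
Why: Ohira–Bestmann (Seyferth–Gilbert) homologation turns the aldehyde into the one-carbon-longer terminal alkyne under carbonate conditions that the secondary bromide tolerates.

Step 15
Reactants: 16 terminal alkyne
Product: 19 triisopropylsilyl ynol ether (C9–CH2–C≡C–OSi(i-Pr)3), via lithium acetylide 17 (not isolated), via lithium ynolate 18 (not isolated)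
Conditions: LiN(SiMe3)2 (2.2 equiv), THF, −78 °C; t-BuOOH (1.1 equiv), −78 → 0 °C; i-Pr3SiOTf, −78 °C
Reagents that add atoms: tert-butyl hydroperoxide, CC(C)(C)OO; triisopropylsilyl trifluoromethanesulfonate, CC(C)[Si](C(C)C)(C(C)C)OS(=O)(=O)C(F)(F)F
Why: Oxidation of a lithium acetylide by lithium tert-butylperoxide to the ynolate followed by O-silylation with a bulky silyl triflate is the established route to silyl ynol ethers, and none of the reagents touches the bromide or the alkenes at low temperature.

Step 16
Reactants: 20 coumalic acid
Product: 21 3,5-dibromo-2H-pyran-2-one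
Conditions: N-bromosuccinimide (2.2 equiv), LiOAc (cat.), MeCN/H2O, 25 → 60 °C
Reagents that add atoms: N-bromosuccinimide, O=C1CCC(=O)N1Br
Why: Bromodecarboxylation (Hunsdiecker type) replaces the C5 carboxyl by bromine through ipso attack and loss of CO2, and electrophilic bromination at the enol-like C3 puts in the second bromine.

Step 17
Reactants: 19 triisopropylsilyl ynol ether; 21 3,5-dibromo-2H-pyran-2-one
Product: 23 aryl triisopropylsilyl ether (2,4-dibromo-6-alkylphenol ring complete; side chain still an alkene), via bicyclic lactone cycloadduct 22 (not isolated)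
Conditions: 21 (1.5 equiv), toluene, 90 °C, sealed tube
Reagents that add atoms: none
Why: Proposed new method: the electron-rich ynol ether 19 and the ambiphilic 2-pyrone 21 are expected to combine in an asynchronous [4+2] cycloaddition across C3 and C6 of the pyrone, after which the bridged lactone 22 loses CO2 by retro-[4+2] to leave the benzene ring; the closest known reaction type is the Diels–Alder/retro-Diels–Alder benzannulation of 2-pyrones with alkynes together with the mild cycloadditions of 3,5-dibromo-2-pyrone with enol ethers, a silyl ynol ether not having served as the alkyne partner. The arene, the only ring closed, forms intermolecularly as a six-membered carbocycle from the two alkyne carbons and pyrone C3–C6 through the bonds C(alkyl)–C6 and C(O)–C3, not by cyclisation of a tether. No new stereocentre remains, because the two bridgehead centres of 22 become arene carbons and the decalin centres are remote. The step needs regioselectivity, which the polarisation of the partners should supply: the ynol ether carbon that carries the CH2 group is its nucleophilic end and bonds to C6, the electrophilic terminus of the pyrone diene, so the oxygen-bearing carbon joins C3 and ends ortho to a bromine. It also needs chemoselectivity, expected because the C8 methylidene and the side-chain alkene are unactivated and far poorer dienophiles than the ynol ether and because the temperature stays under the threshold for the 1,3-silyl shift that turns silyl ynol ethers into silylketenes. Since the halogens come in with the pyrone and the oxygen with the alkyne, the substitution pattern of the phenol is complete when the ring forms and the two alkenes never meet an electrophilic brominating agent.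

Step 18
Reactants: 23 aryl triisopropylsilyl ether
Product: 24 (S)-epoxide of the side-chain alkene
Conditions: L-fructose-derived Shi ketone (30 mol %), KHSO5 (Oxone), K2CO3, Bu4NHSO4, MeCN/CH2(OMe)2/aq. buffer (pH 10.5), 0 °C
Reagents that add atoms: potassium peroxymonosulfate KHSO5, [K+].[O-]S(=O)(=O)OO
Why: Shi asymmetric epoxidation: the chiral dioxirane from the L-fructose-derived ketone delivers oxygen to the face of the trisubstituted alkene that gives the (S)-epoxide under catalyst control, and the electron-richer trisubstituted alkene reacts ahead of the hindered 1,1-disubstituted methylidene.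

Step 19
Reactants: 24 (S)-epoxide
Product: 25 bromohydrin ((R)-CHBr next to the tertiary alcohol)
Conditions: Li2NiBr4, THF, 0 → 25 °C
Reagents that add atoms: dilithium tetrabromonickelate Li2NiBr4 (divalent nickel), [Li+].[Li+].[Ni+2].[Br-].[Br-].[Br-].[Br-]
Why: Regioselective SN2 epoxide opening by a soft bromide source at the less substituted carbon proceeds with inversion and so converts the (S)-epoxide into the (R)-bromide of the target.

Step 20
Reactants: 25 bromohydrin
Product: 26 bromochloride ((R)-CHBr–CMe2Cl), aryl silyl ether
Conditions: 1-chloro-N,N,2-trimethylprop-1-en-1-amine, CH2Cl2, 0 → 25 °C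
Reagents that add atoms: 1-chloro-N,N,2-trimethylprop-1-en-1-amine, CC(C)=C(Cl)N(C)C
Why: Deoxychlorination with anchimeric assistance: the α-chloroenamine (Ghosez reagent) activates the tertiary alcohol under neutral conditions, the neighbouring bromine expels the leaving group to give a bromonium ion, and chloride opens it at the tertiary carbon, so the C–Br bond and its configuration are kept.

Step 21
Reactants: 26 bromochloride aryl silyl ether
Product: 27 target CNP0318265.2
Conditions: Bu4NF, AcOH, THF, 0 °C
Reagents that add atoms: none
Why: Fluoride desilylation of the aryl silyl ether, buffered with acetic acid so that fluoride does not act as a base on the vicinal bromochloride, frees the phenol.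

**Compound list**
1 | andrographolide | C=C1CC[C@@H]2[C@](C)(CO)[C@H](O)CC[C@@]2(C)[C@@H]1C/C=C1/C(=O)OC[C@H]1O | starting material
2 | andrographolide 3,19-acetonide | C=C1CC[C@@H]2[C@]3(C)COC(C)(C)O[C@@H]3CC[C@@]2(C)[C@@H]1C/C=C1/C(=O)OC[C@H]1O | intermediate
3 | acetonide C12 aldehyde (C9–CH2–CHO) | C=C1CC[C@@H]2[C@]3(C)COC(C)(C)O[C@@H]3CC[C@@]2(C)[C@@H]1CC=O | intermediate
4 | 3,19-diol, C12 as 1,3-dioxolane (C3 hydroxyl equatorial, C19 hydroxymethyl axial) | C=C1CC[C@@H]2[C@](C)(CO)[C@H](O)CC[C@@]2(C)[C@@H]1CC1OCCO1 | intermediate
5 | 3-oxo-19-al β-keto aldehyde, C12 dioxolane | C=C1CC[C@@H]2[C@](C)(C=O)C(=O)CC[C@@]2(C)[C@@H]1CC1OCCO1 | intermediate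
6 | 3-oxo-19-oic acid, C12 dioxolane | C=C1CC[C@@H]2[C@](C)(C(=O)O)C(=O)CC[C@@]2(C)[C@@H]1CC1OCCO1 | intermediate
7 | allyl 3-oxo-19-oate, C12 dioxolane | C=C1CC[C@@H]2[C@](C)(C(=O)OCC=C)C(=O)CC[C@@]2(C)[C@@H]1CC1OCCO1 | intermediate
8 | 19-nor-3-ketone, C4 allyl equatorial (anti to C10 methyl) and methyl axial, C12 dioxolane | C=C1CC[C@@H]2[C@@](C)(CC=C)C(=O)CC[C@@]2(C)[C@@H]1CC1OCCO1 | intermediate
9 | axial C3 alcohol of 8 | C=C1CC[C@@H]2[C@@](C)(CC=C)[C@@H](O)CC[C@@]2(C)[C@@H]1CC1OCCO1 | intermediate
10 | equatorial C3 bromide, C4 allyl, C12 dioxolane | C=C1CC[C@@H]2[C@@](C)(CC=C)[C@H](Br)CC[C@@]2(C)[C@@H]1CC1OCCO1 | intermediate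
11 | alkyldisiamylborane (C4 3-borylpropyl) | C=C1CC[C@@H]2[C@@](C)(CCCB(C(C)C(C)C)C(C)C(C)C)[C@H](Br)CC[C@@]2(C)[C@@H]1CC1OCCO1 | intermediate
12 | primary alcohol (C4 3-hydroxypropyl) | C=C1CC[C@@H]2[C@@](C)(CCCO)[C@H](Br)CC[C@@]2(C)[C@@H]1CC1OCCO1 | intermediate
13 | aldehyde (C4 3-oxopropyl) | C=C1CC[C@@H]2[C@@](C)(CCC=O)[C@H](Br)CC[C@@]2(C)[C@@H]1CC1OCCO1 | intermediate
14 | C4 homoprenyl C3 bromide, C12 dioxolane | C=C1CC[C@@H]2[C@@](C)(CCC=C(C)C)[C@H](Br)CC[C@@]2(C)[C@@H]1CC1OCCO1 | intermediate
15 | C12 aldehyde with C3 bromide and C4 homoprenyl | C=C1CC[C@@H]2[C@@](C)(CCC=C(C)C)[C@H](Br)CC[C@@]2(C)[C@@H]1CC=O | intermediate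
16 | terminal alkyne (C9–CH2–C≡CH) | C=C1CC[C@@H]2[C@@](C)(CCC=C(C)C)[C@H](Br)CC[C@@]2(C)[C@@H]1CC#C | intermediate
17 | lithium acetylide of 16 | C=C1CC[C@@H]2[C@@](C)(CCC=C(C)C)[C@H](Br)CC[C@@]2(C)[C@@H]1CC#C[Li] | intermediate
18 | lithium ynolate (C9–CH2–C≡C–OLi) | C=C1CC[C@@H]2[C@@](C)(CCC=C(C)C)[C@H](Br)CC[C@@]2(C)[C@@H]1CC#CO[Li] | intermediate
19 | triisopropylsilyl ynol ether, cycloaddition precursor | C=C1CC[C@@H]2[C@@](C)(CCC=C(C)C)[C@H](Br)CC[C@@]2(C)[C@@H]1CC#CO[Si](C(C)C)(C(C)C)C(C)C | intermediate
20 | coumalic acid | O=C(O)C1=COC(=O)C=C1 | starting material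
21 | 3,5-dibromo-2H-pyran-2-one | O=C1OC=C(Br)C=C1Br | intermediate
22 | bicyclic lactone: 4,7-dibromo-6-(decalinylmethyl)-5-(triisopropylsilyloxy)-2-oxabicyclo[2.2.2]octa-5,7-dien-3-one, both bridgehead epimers | C=C1CC[C@@H]2[C@@](C)(CCC=C(C)C)[C@H](Br)CC[C@@]2(C)[C@@H]1CC1=C(O[Si](C(C)C)(C(C)C)C(C)C)C2(Br)C=C(Br)C1OC2=O | intermediate
23 | aryl triisopropylsilyl ether with side-chain alkene | C=C1CC[C@@H]2[C@@](C)(CCC=C(C)C)[C@H](Br)CC[C@@]2(C)[C@@H]1Cc1cc(Br)cc(Br)c1O[Si](C(C)C)(C(C)C)C(C)C | intermediate
24 | (S)-epoxide of the side chain | C=C1CC[C@@H]2[C@@](C)(CC[C@@H]3OC3(C)C)[C@H](Br)CC[C@@]2(C)[C@@H]1Cc1cc(Br)cc(Br)c1O[Si](C(C)C)(C(C)C)C(C)C | intermediate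
25 | bromohydrin, (R)-CHBr and tertiary alcohol | C=C1CC[C@@H]2[C@@](C)(CC[C@@H](Br)C(C)(C)O)[C@H](Br)CC[C@@]2(C)[C@@H]1Cc1cc(Br)cc(Br)c1O[Si](C(C)C)(C(C)C)C(C)C | intermediate
26 | bromochloride aryl silyl ether | C=C1CC[C@@H]2[C@@](C)(CC[C@@H](Br)C(C)(C)Cl)[C@H](Br)CC[C@@]2(C)[C@@H]1Cc1cc(Br)cc(Br)c1O[Si](C(C)C)(C(C)C)C(C)C | intermediate
27 | CNP0318265.2 | C=C1CC[C@@H]2[C@@](C)(CC[C@@H](Br)C(C)(C)Cl)[C@H](Br)CC[C@@]2(C)[C@@H]1Cc1cc(Br)cc(Br)c1O | target

**Step count and risks**

Total: 21 steps. Longest linear sequence: 20 steps (steps 1–15 and 17–21 from andrographolide); the pyrone branch is step 16.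

Steps most likely to fail:

1. Step 17 (proposed new method). The silyl ynol ether may undergo the 1,3-silyl shift to the silylketene, or add stepwise to the pyrone and collapse to [2+2]-type products, faster than the [4+2] union, so that no arene forms.
 Fallback, from alkyne 16 back to 23, by the known cycloaddition of 2-pyrones with ketene acetals. Ynolate 18 is generated as in step 15 but quenched with aqueous acid, which gives through the ketene the one-carbon-longer carboxylic acid F1. Two equivalents of LiN(i-Pr)2 and Me3SiCl convert it into the bis(trimethylsilyl) ketene acetal F2. Heating F2 with pyrone 21 in toluene should give the cycloadduct, which loses CO2 and then trimethylsilanol to aromatise, and aqueous work-up gives the free phenol F3. Silylation with i-Pr3SiOTf and 2,6-lutidine returns to 23.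

2. Step 9. Anti elimination toward C2 and a 1,2-shift of the antiperiplanar axial C4 methyl from the activated axial alcohol may outrun bimolecular substitution at this neopentyl carbon.
 Fallback, from alcohol 9 back to 10: the one-pot phosphonium activation is replaced by a two-stage sulfonate displacement. ClCH2SO2Cl and pyridine at 0 °C give the isolable axial chloromethanesulfonate F4, a leaving group displaced readily at hindered secondary carbons but less prone to ionise than a triflate. F4 is then treated with Bu4NBr in toluene, which supplies unsolvated bromide in a non-ionising medium and should give 10 with inversion. This remains an SN2 at the same carbon, so it lowers the risk but does not remove it.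

3. Step 20. Proton loss from the bromonium or tertiary cation (giving the isopropenyl allylic bromide) or chloride attack at the secondary carbon may compete with the intended opening at the tertiary carbon.
 Fallback, from epoxide 24 back to 26, with the order of halogen introduction reversed. TiCl4 in CH2Cl2 at −78 °C opens the epoxide at the tertiary carbon to give the chlorohydrin F5 (tertiary chloride, (S)-secondary alcohol, C–O bond at the stereocentre untouched). Appel bromination (CBr4, PPh3) of the secondary alcohol with inversion then gives the (R)-bromide 26; this route also bypasses step 19.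

**Further compounds**
F1 | step 17 | homologous carboxylic acid (C9–CH2–CH2–CO2H) | C=C1CC[C@@H]2[C@@](C)(CCC=C(C)C)[C@H](Br)CC[C@@]2(C)[C@@H]1CCC(=O)O
F2 | step 17 | bis(trimethylsilyl) ketene acetal of F1 | C=C1CC[C@@H]2[C@@](C)(CCC=C(C)C)[C@H](Br)CC[C@@]2(C)[C@@H]1CC=C(O[Si](C)(C)C)O[Si](C)(C)C
F3 | step 17 | free phenol with side-chain alkene | C=C1CC[C@@H]2[C@@](C)(CCC=C(C)C)[C@H](Br)CC[C@@]2(C)[C@@H]1Cc1cc(Br)cc(Br)c1O
F4 | step 9 | axial C3 chloromethanesulfonate of 9 | C=C1CC[C@@H]2[C@@](C)(CC=C)[C@@H](OS(=O)(=O)CCl)CC[C@@]2(C)[C@@H]1CC1OCCO1
F5 | step 20 | chlorohydrin (tertiary chloride, (S)-secondary alcohol) | C=C1CC[C@@H]2[C@@](C)(CC[C@H](O)C(C)(C)Cl)[C@H](Br)CC[C@@]2(C)[C@@H]1Cc1cc(Br)cc(Br)c1O[Si](C(C)C)(C(C)C)C(C)C
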